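## The problem

The target is a trans-fused hydroazulene. Daucane numbering is used throughout: ring A is the five-membered ring C1–C5, ring B the seven-membered ring C1, C5–C10; C1 is the quaternary, methyl-bearing fusion carbon, C4 the isopropyl carbinol, C5 the fusion CH, C6 the ester carbinol, C8=C9 the alkene with methyl on C8, and C10 the ketone. Four stereocentres sit on adjacent atoms (C1, C5, C4 in ring A and C6 on ring B). They can be set as a relay: C1 absolutely, C5 trans to the larger C1 substituent, C4 by attack of a nucleophile anti to the C5 side chain, and C6 by hydride delivered from the C4 hydroxyl. The tertiary C4 alcohol will not survive strong acid. Whenever C6 is a ketone, the C4 oxygen is β to it (retro-aldol, β-elimination) and C5 becomes epimerisable. In the target, C7 is γ to the enone and C6 carries a carboxylate, so base can expel the ester through the dienolate. A ring B that holds a C6 ketone and the C10 enone together is a vinylogous 1,3-diketone whose double bond can move between C8=C9 and C7=C8; this must be avoided. The enabling feature is that C1 is β and C5 is α to the oxygenated C4. Ring A is therefore a masked 3-methylcyclopentanone, and the two ring B bonds C1–C10 and C5–C6 are the bonds formed at the β- and α-carbons of 3-methylcyclopent-2-en-1-one by conjugate addition and enolate trapping.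

## Retrosynthesis

**C8=C9 π bond (20 → 19).** The unsaturation is removed first, so that the last step is a dehydrogenation of saturated ketone 19. The neighbouring option, closing ring B onto a triple bond to obtain the enone directly, is one step shorter, but it puts a C6 ketone and the C10 enone in the same ring and leaves the alkene position undefined. In 19 the C10 ketone can enolise only toward C9 because C1 is quaternary, so the position of the new alkene is fixed, and the base-sensitive enone/ester pair is formed under non-basic conditions.

**O6–acyl bond (19 → 18).** The aroyl group is cut from O6. Diol 18 has one secondary and one hindered tertiary hydroxyl, so plain acylation is selective. An earlier acylation is not possible because C6 must pass through the ketone stage.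

**C6–H bond (18 → 17).** The C6 carbinol is traced to the ketone of hydroxy diketone 17. The C4 hydroxyl and O6 are 1,3-anti, which is the pattern produced by intramolecular hydride delivery from a β-hydroxyl. An external hydride would have to choose between two ketones and two faces.

**C7–C8 bond (17 → 15, through 16).** Ring B is opened between C7 and C8, giving cyclopentane 15 with a methyl ketone on C5 and an (E)-but-2-enoyl group on C1. The forward reaction is a 7-endo-trig intramolecular Michael addition of the C7 enolate. A closure at C8=C9 by metathesis or carbonyl olefination would need C7 already bonded to C8, which the methyl group brought in by acetaldehyde does not offer. The competing aldol at C10 would form a strained trans-fused bicyclo[3.3.0]octane and is reversible. The C4 hydroxyl is silylated for this step so that no alkoxide β to the C6 ketone can trigger retro-aldol cleavage.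

**Oxidation levels and C9–C10 bond (15 → 14 → 13 → 12 → 11).** Diketone 14 comes from triol 13 by one oxidation of both secondary carbinols; this is why neither carbinol configuration matters. The C9–C10 bond is cut to aldehyde 11 and an (E)-propenyl nucleophile. Aldehyde 11 has no α-hydrogen and cannot close a lactol with the trans C4 hydroxyl.

**C10 unmasking and C4–isopropyl bond (11 → 9 → 8 → 7 → 6).** The aldehyde comes from the vinyl group of 9 by ozonolysis. The isopropyl group is cut from C4 to give ketone 8; the nucleophile must enter anti to the C5 side chain. The vinyl group comes from the vinylsilane of 7 by protodesilylation. This acid step is placed before the acid-labile tertiary alcohol exists, and the C6 hydroxyl of 6 is protected as a triisopropylsilyl ether that survives it.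

**C1–C10 and C5–C6 bonds (6 → 3 + 2 + 4).** Both bonds are cut at once: enone 3, alkenylalane 2 and acetaldehyde 4. Alkylating a preformed 3,3-disubstituted cyclopentanone at C5 would fight the kinetic preference for the unhindered α-carbon. Here the enolate is born regiospecifically by the conjugate addition and is used at once. The precursors are three commodity-level compounds with no stereocentre; the forward step must deliver the quaternary centre with catalyst control and the trans C1/C5 relationship with substrate control.

**C–Al bond (2 → 1).** The alane is traced to ethynyltrimethylsilane 1 by hydroalumination, with aluminium placed on the silicon-bearing carbon.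

## Roads not taken

**Alternative 1: asymmetric intramolecular Buchner reaction.** The cut removes the bonds from C5 to C1 and to C6. In the forward sense diazoketone A2, with Cu(MeCN)4PF6 (monovalent copper) and a chiral bis(oxazoline), adds its carbene carbon across the ipso/ortho bond of the cresol ether. The fused cyclopropane then opens electrocyclically to bicyclic trienone A1. Ring A and the seven-membered ring arise in one catalytic asymmetric step from a flat aromatic, and in steps to the carbon framework this road is clearly shorter than the chosen one. Its weak points for this target are: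
- only C5 is set, and it sits α to the C4 ketone on a cycloheptatriene prone to hydrogen shifts;
- C1 has no methyl, so the quaternary centre must be made later, trans to H5, next to an epimerisable carbon;
- C6 has no oxygen and would have to be oxidised selectively among three ring alkenes;
- the ortho methoxy group may steer the carbene to the other arene bond.

Against the brevity of this road, the chosen plan sets C1 first under catalyst control and gives every later centre a defined controller.

**Alternative 2: one-carbon ring expansion of a trans-hydrindanone.** The cut excises C9. Silyl enol ether A4 is cyclopropanated at C10=C8 with Et2Zn and CH2I2. The three-membered ring is opened at its internal bond with FeCl3 (trivalent iron), and HCl is lost with NaOAc, giving A3, the C4 triethylsilyl ether of the target. This road is better than the chosen one in one respect: the enone comes out with its regiochemistry built in, and no seven-membered ring has to be closed. Its cost is upstream. A4 is a trans-hydrindane that already carries all four stereocentres, the angular methyl and the tertiary carbinol, and it is no easier to make than the daucane itself. The cyclopropanation has to occur on a tetrasubstituted, neopentyl enol ether. The one-electron oxidant meets an electron-rich anisoate, and the final base treatment meets the base-labile ester. The chosen plan forms ring B directly from a monocyclic precursor made by one catalytic step; it pays with a Michael closure and a last-step dehydrogenation.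

**Alternative 3: carbenoid C–H insertion.** The cut is C1–C5. Rh2(OAc)4 (divalent rhodium) decomposes diazo keto ester A6, and the carbenoid carbon inserts into the tertiary C–H bond with retention to give cyclopentanone A5. The 1,5-insertion is reliable, the quaternary centre comes from an easily secured methyl-branched stereocentre, and A5 carries C6 as an ester and C10 as a protected primary alcohol. These two differentiated one-carbon handles suit a three-carbon ring B annulation better than the methyl carbinol and vinylsilane of 6, so in that respect A5 is the better intermediate. Against this, A6 needs a linear synthesis with stoichiometric chirality and a diazo transfer. The β-keto ester of A5 is enolised by the isopropyl nucleophile needed at C4, so extra redox and protection steps follow, and C7–C9 must all still be added. The chosen plan reaches the same substitution pattern in two steps with catalytic asymmetry and brings C7 with it; the price is that C6 must be oxidised, used as an enolate and reset.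

Key step: step 2

Remark on the chemistry: centres that are erased later are carried as mixtures and left undefined in the SMILES (ozonide carbon in 10, C10 carbinol in 12 and 13, C8 in 16–19). C6 of 6–13 is drawn as the anti-aldol epimer, although either epimer serves. The ligand antipode that gives the S quaternary carbon is assumed.

## Route

Step 1
Reactants: 1 ethynyltrimethylsilane
Product: 2 diisobutyl[1-(trimethylsilyl)ethenyl]aluminium
Conditions: iBu2AlH (1.0 equiv), hexanes/THF, 55 °C; solution used directly
Reagents that add atoms: diisobutylaluminium hydride, CC(C)C[AlH]CC(C)C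
Why: Hydroalumination of a silyl alkyne; aluminium adds to the silicon-bearing carbon, where the developing negative charge is stabilised α to silicon, and hydrogen to the terminal carbon.

Step 2
Reactants: 3 3-methylcyclopent-2-en-1-one; 2 diisobutyl[1-(trimethylsilyl)ethenyl]aluminium; 4 acetaldehyde
Product: 6 (2S,3S)-2-[(1S)-1-hydroxyethyl]-3-methyl-3-[1-(trimethylsilyl)ethenyl]cyclopentan-1-one, via aluminium enolate 5 (not isolated)
Conditions: Cu(OTf)2 (10 mol %), chiral sulfonate-bearing NHC transferred from its silver carbene (5 mol %, made from the imidazolinium sulfonate and Ag2O), 2 (2 equiv), THF, −30 °C; then CH3CHO (5 equiv), −78 °C; aq. KNaC4H4O6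
Reagents that add atoms: none
Why: Cu(OTf)2 (divalent copper) is reduced by the alane to a monovalent copper–NHC complex, which takes the silylethenyl group by transmetalation and delivers it to C1 of 3 by π-complexation, oxidative addition and reductive elimination, leaving aluminium enolate 5 with its double bond fixed at C4=C5. The closest known reaction type is the NHC–copper-catalysed enantioselective conjugate addition of silicon-substituted alkenylaluminium reagents to β-substituted cyclopentenones, joined to aldol trapping of the aluminium enolate. No ring is closed; the two skeletal bonds C1–C10 and C5–C6 are formed. C1 is set by the catalyst, whose sulfonate arm bridges copper and aluminium and opens one enone face. C5 is set by the substrate: acetaldehyde reacts through a closed six-membered aluminium-bound transition state on the enolate face anti to the bulky silylethenyl group, which gives the trans C1/C5 relationship of the ring fusion. C6 follows from the chair transition state of the ring enolate (anti aldol drawn) but is not needed, since C6 is oxidised in step 9. The step needs 1,4- over 1,2-addition (secured by copper), a regiodefined enolate (secured because 5 is made by the addition and used without equilibration) and aldol addition faster than hydride transfer from the isobutyl groups (excess aldehyde at −78 °C).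

Step 3
Reactants: 6 (2S,3S)-2-[(1S)-1-hydroxyethyl]-3-methyl-3-[1-(trimethylsilyl)ethenyl]cyclopentan-1-one
Product: 7 (2S,3S)-3-methyl-2-[(1S)-1-(triisopropylsilyloxy)ethyl]-3-[1-(trimethylsilyl)ethenyl]cyclopentan-1-one
Conditions: iPr3SiOTf, 2,6-lutidine, CH2Cl2, −78 → 0 °C
Reagents that add atoms: triisopropylsilyl trifluoromethanesulfonate, CC(C)[Si](OS(=O)(=O)C(F)(F)F)(C(C)C)C(C)C
Why: Silylation of a secondary alcohol with a silyl triflate and a hindered base; it stops retro-aldol and dehydration of the β-hydroxy ketone, and the triisopropylsilyl ether is chosen because it survives the acid of step 4.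

Step 4
Reactants: 7 (2S,3S)-3-methyl-2-[(1S)-1-(triisopropylsilyloxy)ethyl]-3-[1-(trimethylsilyl)ethenyl]cyclopentan-1-one
Product: 8 (2S,3R)-3-ethenyl-3-methyl-2-[(1S)-1-(triisopropylsilyloxy)ethyl]cyclopentan-1-one
Conditions: CF3CO2H, CH2Cl2, 0 °C → rt
Reagents that add atoms: none
Why: Protodesilylation of a vinylsilane (electrophilic substitution of silicon by a proton), known for exactly this kind of conjugate adduct; it is run now because no acid-labile tertiary alcohol is present yet, and the smaller vinyl group also opens the upper face of C4 for step 5.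

Step 5
Reactants: 8 (2S,3R)-3-ethenyl-3-methyl-2-[(1S)-1-(triisopropylsilyloxy)ethyl]cyclopentan-1-one
Product: 9 (1R,2S,3R)-3-ethenyl-3-methyl-1-(propan-2-yl)-2-[(1S)-1-(triisopropylsilyloxy)ethyl]cyclopentan-1-ol
Conditions: iPrMgCl, CeCl3 (anhydrous), THF, −78 → 0 °C
Reagents that add atoms: isopropylmagnesium chloride, CC(C)[Mg]Cl
Why: Organocerium 1,2-addition, which suppresses enolisation and hydride transfer from the isopropyl reagent; the nucleophile attacks the cyclopentanone anti to the bulky α side chain on C5 and to the C1 methyl on the same face, setting C4 with the hydroxyl cis to the side chain.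

Step 6
Reactants: 9 (1R,2S,3R)-3-ethenyl-3-methyl-1-(propan-2-yl)-2-[(1S)-1-(triisopropylsilyloxy)ethyl]cyclopentan-1-ol
Product: 11 (1S,2S,3R)-3-hydroxy-1-methyl-3-(propan-2-yl)-2-[(1S)-1-(triisopropylsilyloxy)ethyl]cyclopentane-1-carbaldehyde, via ozonide 10 (not isolated)
Conditions: O3, CH2Cl2, −78 °C; then PPh3, −78 °C → rt
Reagents that add atoms: ozone, O=[O+][O-]
Why: Ozonolysis of the only alkene with reductive work-up; the aldehyde has no α-hydrogen and cannot form a lactol with the trans C4 hydroxyl.

Step 7
Reactants: 11 (1S,2S,3R)-3-hydroxy-1-methyl-3-(propan-2-yl)-2-[(1S)-1-(triisopropylsilyloxy)ethyl]cyclopentane-1-carbaldehyde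
Product: 12 (1R,2S,3S)-3-[(2E)-1-hydroxybut-2-en-1-yl]-3-methyl-1-(propan-2-yl)-2-[(1S)-1-(triisopropylsilyloxy)ethyl]cyclopentan-1-ol (both carbinol epimers)
Conditions: (E)-1-bromoprop-1-ene, t-BuLi (2 equiv per bromide), Et2O, −78 °C; then 11 (0.4 equiv), THF, −78 → 0 °C; H2O
Reagents that add atoms: (E)-1-bromoprop-1-ene, C/C=C/Br
Why: 1,2-Addition of an alkenyllithium to an aldehyde; lithium–bromine exchange keeps the E geometry, one equivalent of reagent is consumed by the tertiary hydroxyl, and the new carbinol configuration is erased in step 9.

Step 8
Reactants: 12 (1R,2S,3S)-3-[(2E)-1-hydroxybut-2-en-1-yl]-3-methyl-1-(propan-2-yl)-2-[(1S)-1-(triisopropylsilyloxy)ethyl]cyclopentan-1-ol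
Product: 13 (1R,2S,3S)-3-[(2E)-1-hydroxybut-2-en-1-yl]-2-[(1S)-1-hydroxyethyl]-3-methyl-1-(propan-2-yl)cyclopentan-1-ol
Conditions: Bu4NF, THF, rt → 40 °C
Reagents that add atoms: none
Why: Fluoride cleavage of the silyl ether; nothing else in 12 is fluoride- or base-sensitive.

Step 9
Reactants: 13 (1R,2S,3S)-3-[(2E)-1-hydroxybut-2-en-1-yl]-2-[(1S)-1-hydroxyethyl]-3-methyl-1-(propan-2-yl)cyclopentan-1-ol
Product: 14 (2E)-1-[(1S,2R,3R)-2-acetyl-3-hydroxy-1-methyl-3-(propan-2-yl)cyclopentyl]but-2-en-1-one
Conditions: Dess–Martin periodinane (3 equiv), CH2Cl2, 0 °C → rt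
Reagents that add atoms: none
Why: Dess–Martin oxidation of both secondary alcohols in one operation; the tertiary alcohol cannot be oxidised, and the trans arrangement at C5 is the more stable one (acetyl anti to the isopropyl and enoyl groups), so it is not at risk.

Step 10
Reactants: 14 (2E)-1-[(1S,2R,3R)-2-acetyl-3-hydroxy-1-methyl-3-(propan-2-yl)cyclopentyl]but-2-en-1-one
Product: 15 (2E)-1-[(1S,2R,3R)-2-acetyl-1-methyl-3-(propan-2-yl)-3-(trimethylsilyloxy)cyclopentyl]but-2-en-1-one
Conditions: N-(trimethylsilyl)imidazole, CH2Cl2, rt
Reagents that add atoms: N-(trimethylsilyl)imidazole, C[Si](C)(C)n1ccnc1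
Why: Silylation of the tertiary alcohol with a neutral silyl donor that leaves ketones alone; with no free hydroxyl β to the C6 ketone, the base of step 11 cannot start a retro-aldol opening of ring A.

Step 11
Reactants: 15 (2E)-1-[(1S,2R,3R)-2-acetyl-1-methyl-3-(propan-2-yl)-3-(trimethylsilyloxy)cyclopentyl]but-2-en-1-one
Product: 17 (1S,4R,5R)-4-hydroxydaucane-6,10-dione (C8 epimers), via silyl-protected diketone 16 (not isolated)
Conditions: KN(SiMe3)2 (1.1 equiv), THF (high dilution), −78 → −20 °C; AcOH, −78 °C; then 1 M HCl, THF, 0 °C
Reagents that add atoms: none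
Why: Intramolecular Michael addition (7-endo-trig, allowed): kinetic deprotonation occurs at the methyl group C7 and not at the crowded C5, and the enolate adds to C8 of the s-trans enone to close ring B; the rival aldol at C10 would give a strained, reversible trans-bicyclo[3.3.0]octane; C8 is formed as a mixture that step 14 erases, and the acid work-up removes the tertiary silyl ether.

Step 12
Reactants: 17 (1S,4R,5R)-4-hydroxydaucane-6,10-dione
Product: 18 (1S,4R,5S,6S)-4,6-dihydroxydaucan-10-one (C8 epimers)
Conditions: Me4NBH(OAc)3, MeCN/AcOH (1:1), −30 → −20 °C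
Reagents that add atoms: none
Why: Hydroxyl-directed (Evans–Saksena) reduction: the C4 hydroxyl exchanges with acetate on boron and hydride is delivered to C6 through a six-membered chair with ring B carbon C7 equatorial; the trans fusion fixes the pucker of ring A so that this chair brings hydride in anti to H5, giving the 1,3-anti diol with O6 cis to H5 (6S); the C10 ketone has no hydroxyl in reach, is flanked by quaternary C1, and is inert to this weak hydride donor.

Step 13
Reactants: 18 (1S,4R,5S,6S)-4,6-dihydroxydaucan-10-one
Product: 19 (1S,4R,5S,6S)-4-hydroxy-10-oxodaucan-6-yl 4-methoxybenzoate (C8 epimers)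
Conditions: 4-MeOC6H4COCl, pyridine, DMAP (cat.), CH2Cl2, 0 °C → rt
Reagents that add atoms: 4-methoxybenzoyl chloride, COc1ccc(cc1)C(Cl)=O
Why: Acylation with nucleophilic catalysis; only the secondary C6 hydroxyl reacts, the tertiary C4 hydroxyl being too hindered.

Step 14
Reactants: 19 (1S,4R,5S,6S)-4-hydroxy-10-oxodaucan-6-yl 4-methoxybenzoate
Product: 20 (1S,4R,5S,6S)-4-hydroxy-10-oxodauc-8-en-6-yl 4-methoxybenzoate [(3R,3aS,4S,8aS)-3-hydroxy-6,8a-dimethyl-8-oxo-3-(propan-2-yl)-1,2,3,3a,4,5,8,8a-octahydroazulen-4-yl 4-methoxybenzoate]
Conditions: IBX (2.5 equiv), DMSO/toluene, 70 °C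
Reagents that add atoms: none
Why: Ketone dehydrogenation with 2-iodoxybenzoic acid via the enol: C10 can enolise only toward C9 because C1 is quaternary, so the alkene can form only at C8=C9 and both C8 epimers converge; the medium is not basic, so the ester at C6 is not eliminated, and tertiary alcohols are not oxidised.

## Compound list

1 | ethynyltrimethylsilane | C#C[Si](C)(C)C | starting material
2 | diisobutyl[1-(trimethylsilyl)ethenyl]aluminium | C=C([Si](C)(C)C)[Al](CC(C)C)CC(C)C | intermediate
3 | 3-methylcyclopent-2-en-1-one | CC1=CC(=O)CC1 | starting material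
4 | acetaldehyde | CC=O | starting material
5 | diisobutylaluminium (3S)-3-methyl-3-[1-(trimethylsilyl)ethenyl]cyclopent-1-en-1-olate | CC(C)C[Al](CC(C)C)OC1=C[C@@](C)(C(=C)[Si](C)(C)C)CC1 | intermediate (not isolated)
6 | (2S,3S)-2-[(1S)-1-hydroxyethyl]-3-methyl-3-[1-(trimethylsilyl)ethenyl]cyclopentan-1-one | C[C@H](O)[C@@H]1[C@@](C)(C(=C)[Si](C)(C)C)CCC1=O | intermediate
7 | (2S,3S)-3-methyl-2-[(1S)-1-(triisopropylsilyloxy)ethyl]-3-[1-(trimethylsilyl)ethenyl]cyclopentan-1-one | C[C@H](O[Si](C(C)C)(C(C)C)C(C)C)[C@@H]1[C@@](C)(C(=C)[Si](C)(C)C)CCC1=O | intermediate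
8 | (2S,3R)-3-ethenyl-3-methyl-2-[(1S)-1-(triisopropylsilyloxy)ethyl]cyclopentan-1-one | C[C@H](O[Si](C(C)C)(C(C)C)C(C)C)[C@@H]1[C@@](C)(C=C)CCC1=O | intermediate
9 | (1R,2S,3R)-3-ethenyl-3-methyl-1-(propan-2-yl)-2-[(1S)-1-(triisopropylsilyloxy)ethyl]cyclopentan-1-ol | C[C@H](O[Si](C(C)C)(C(C)C)C(C)C)[C@@H]1[C@@](C)(C=C)CC[C@@]1(O)C(C)C | intermediate
10 | (1R,2S,3S)-3-methyl-1-(propan-2-yl)-2-[(1S)-1-(triisopropylsilyloxy)ethyl]-3-(1,2,4-trioxolan-3-yl)cyclopentan-1-ol (ozonide, trioxolane carbon undefined) | C[C@H](O[Si](C(C)C)(C(C)C)C(C)C)[C@@H]1[C@@](C)(C2OOCO2)CC[C@@]1(O)C(C)C | intermediate (not isolated)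
11 | (1S,2S,3R)-3-hydroxy-1-methyl-3-(propan-2-yl)-2-[(1S)-1-(triisopropylsilyloxy)ethyl]cyclopentane-1-carbaldehyde | C[C@H](O[Si](C(C)C)(C(C)C)C(C)C)[C@@H]1[C@@](C)(C=O)CC[C@@]1(O)C(C)C | intermediate
12 | (1R,2S,3S)-3-[(2E)-1-hydroxybut-2-en-1-yl]-3-methyl-1-(propan-2-yl)-2-[(1S)-1-(triisopropylsilyloxy)ethyl]cyclopentan-1-ol (carbinol epimers) | C[C@H](O[Si](C(C)C)(C(C)C)C(C)C)[C@@H]1[C@@](C)(C(O)/C=C/C)CC[C@@]1(O)C(C)C | intermediate
13 | (1R,2S,3S)-3-[(2E)-1-hydroxybut-2-en-1-yl]-2-[(1S)-1-hydroxyethyl]-3-methyl-1-(propan-2-yl)cyclopentan-1-ol (carbinol epimers) | C[C@H](O)[C@@H]1[C@@](C)(C(O)/C=C/C)CC[C@@]1(O)C(C)C | intermediate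
14 | (2E)-1-[(1S,2R,3R)-2-acetyl-3-hydroxy-1-methyl-3-(propan-2-yl)cyclopentyl]but-2-en-1-one | CC(=O)[C@@H]1[C@@](C)(C(=O)/C=C/C)CC[C@@]1(O)C(C)C | intermediate
15 | (2E)-1-[(1S,2R,3R)-2-acetyl-1-methyl-3-(propan-2-yl)-3-(trimethylsilyloxy)cyclopentyl]but-2-en-1-one | CC(=O)[C@@H]1[C@@](C)(C(=O)/C=C/C)CC[C@@]1(O[Si](C)(C)C)C(C)C | intermediate
16 | (1S,4R,5R)-4-(trimethylsilyloxy)daucane-6,10-dione (C8 epimers) | O=C1CC(C)CC(=O)[C@@]2(C)CC[C@@](O[Si](C)(C)C)(C(C)C)[C@H]12 | intermediate (not isolated)
17 | (1S,4R,5R)-4-hydroxydaucane-6,10-dione (C8 epimers) | O=C1CC(C)CC(=O)[C@@]2(C)CC[C@@](O)(C(C)C)[C@H]12 | intermediate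
18 | (1S,4R,5S,6S)-4,6-dihydroxydaucan-10-one (C8 epimers) | O[C@H]1CC(C)CC(=O)[C@@]2(C)CC[C@@](O)(C(C)C)[C@H]12 | intermediate
19 | (1S,4R,5S,6S)-4-hydroxy-10-oxodaucan-6-yl 4-methoxybenzoate (C8 epimers) | COc1ccc(cc1)C(=O)O[C@H]1CC(C)CC(=O)[C@@]2(C)CC[C@@](O)(C(C)C)[C@H]12 | intermediate
20 | (3R,3aS,4S,8aS)-3-hydroxy-6,8a-dimethyl-8-oxo-3-(propan-2-yl)-1,2,3,3a,4,5,8,8a-octahydroazulen-4-yl 4-methoxybenzoate | COc1ccc(C(=O)O[C@H]2CC(C)=CC(=O)[C@@]3(C)CC[C@@](O)(C(C)C)[C@H]23)cc1 | target

## Step count and least certain steps

Total: 14 steps. Longest linear sequence: 14 steps (1 → 20); 13 steps counted from enone 3.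

**Step 2 (key step).** The diisobutylaluminium enolate is flanked by the new quaternary carbon and may add to acetaldehyde slowly. Hydride transfer from an isobutyl group to the aldehyde, or consumption of the aldehyde by excess alkenylalane, could then outrun C–C bond formation. The aldolate could also revert on warming. Fallback: the event is divided. Enolate 5, made as before from 3 and 2, is trapped with Et3SiOTf to give the triethylsilyl enol ether F1, which is isolated. A Mukaiyama aldol addition of F1 to acetaldehyde 4 with TiCl4 in CH2Cl2 at −78 °C, through an open transition state on the face anti to the silylethenyl group, returns to the route at 6. Either C6 epimer is usable.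

**Step 11.** The 7-endo-trig closure may be slow. γ-Deprotonation of the butenoyl group and intermolecular Michael addition could then compete, and once C5 is enolised the silanolate on C4 can be lost by β-elimination. Fallback: the nucleophile is made neutral and the acceptor is activated instead. From 15, LiN(iPr)2 with Me3SiCl at −78 °C gives the kinetic C7 trimethylsilyl enol ether F2. TiCl4 in CH2Cl2 at −78 °C then promotes an intramolecular Mukaiyama–Michael addition, and acidic work-up returns to the route at 17.

**Step 12.** Exchange of acetate for the crowded tertiary C4 hydroxyl may be too slow for intramolecular delivery, leading to no reaction or loss of facial control. Fallback: from 17, LiBH(s-Bu)3 at −78 °C is used without direction. It should select the less shielded C6 carbonyl over the neopentyl C10 carbonyl and approach anti to the axial C1 methyl, giving the C6 epimer, (1S,4R,5S,6R)-4,6-dihydroxydaucan-10-one F3. A Mitsunobu esterification with 4-methoxybenzoic acid, PPh3 and diisopropyl azodicarboxylate then inverts C6 while installing the ester, returning to the route at 19.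

**Step 14.** Enolisation of the neopentyl C10 ketone may be sluggish at a temperature the product tolerates, and prolonged heating in DMSO could cause thermal loss of the C6 ester from the enone. Fallback: a Saegusa–Ito sequence from 19. Me3SiOTf and Et3N give the bis-silyl compound F4 (C9=C10 silyl enol ether, C4 silyl ether). Pd(OAc)2 (divalent palladium) in MeCN at rt gives the enone as its C4 trimethylsilyl ether F5, and citric acid in MeOH frees the tertiary alcohol to reach 20.

## Further compounds

F1 | step 2 | triethyl({(3S)-3-methyl-3-[1-(trimethylsilyl)ethenyl]cyclopent-1-en-1-yl}oxy)silane | CC[Si](CC)(CC)OC1=C[C@@](C)(C(=C)[Si](C)(C)C)CC1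
F2 | step 11 | C7 trimethylsilyl enol ether of 15 (C6(OSiMe3)=C7H2, C4 silyl ether kept) | C=C(O[Si](C)(C)C)[C@@H]1[C@@](C)(C(=O)/C=C/C)CC[C@@]1(O[Si](C)(C)C)C(C)C
F3 | step 12 | (1S,4R,5S,6R)-4,6-dihydroxydaucan-10-one (C6 epimer of 18, C8 epimers) | O[C@@H]1CC(C)CC(=O)[C@@]2(C)CC[C@@](O)(C(C)C)[C@H]12
F4 | step 14 | C9=C10 trimethylsilyl enol ether and C4 trimethylsilyl ether of 19 | COc1ccc(cc1)C(=O)O[C@H]1CC(C)C=C(O[Si](C)(C)C)[C@@]2(C)CC[C@@](O[Si](C)(C)C)(C(C)C)[C@H]12
F5 | step 14 | C4 trimethylsilyl ether of 20 | COc1ccc(cc1)C(=O)O[C@H]1CC(C)=CC(=O)[C@@]2(C)CC[C@@](O[Si](C)(C)C)(C(C)C)[C@H]12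
A1 | alternative 1 | (8aR)-4-methoxy-6-methyl-3,8a-dihydroazulen-1(2H)-one (methoxy on C10, methyl on C8 in daucane numbering) | O=C1CCC2=C(OC)C=C(C)C=C[C@@H]12
A2 | alternative 1 | 1-diazo-4-(2-methoxy-4-methylphenyl)butan-2-one | COc1cc(C)ccc1CCC(=O)C=[N+]=[N-]
A3 | alternative 2 | C4 triethylsilyl ether of the target | COc1ccc(cc1)C(=O)O[C@H]2CC(C)=CC(=O)[C@@]3(C)CC[C@@](O[Si](CC)(CC)CC)(C(C)C)[C@H]23
A4 | alternative 2 | trans-hydrindane trimethylsilyl enol ether (C10–OSiMe3, C10=C8, C6 4-methoxybenzoate, C4 triethylsilyl ether; C9 absent) | COc1ccc(cc1)C(=O)O[C@H]2CC(C)=C(O[Si](C)(C)C)[C@@]3(C)CC[C@@](O[Si](CC)(CC)CC)(C(C)C)[C@H]23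
A5 | alternative 3 | methyl (1R,2S)-2-{[(tert-butyldiphenylsilyl)oxy]methyl}-2-methyl-5-oxocyclopentane-1-carboxylate | COC(=O)[C@@H]1[C@@](C)(CO[Si](C(C)(C)C)(c2ccccc2)c2ccccc2)CCC1=O
A6 | alternative 3 | methyl (6S)-7-[(tert-butyldiphenylsilyl)oxy]-2-diazo-6-methyl-3-oxoheptanoate | COC(=O)C(=[N+]=[N-])C(=O)CC[C@H](C)CO[Si](C(C)(C)C)(c1ccccc1)c1ccccc1
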